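Ring A of the chromene is disconnected at C4a–C5 and C6–C7, and the pyran at O1–C2. Around ring A the order C7–OH, C8–H, C8a–O1, C4a–C4, C5–H, C6–acyl is that of a 1,3-dioxygenated diene joined to a propiolate, and C4 can enter as a carbinol. In one operation a Diels–Alder addition, aromatisation and oxa-6π closure should turn an open-chain tris(silyloxy)triene and methyl propiolate into the linear 7-hydroxy-2,2-dimethylchromene-6-carboxylate, with no linear/angular question. The triene comes from methyl acetoacetate and 3-methylbut-2-enal. A Claisen condensation with silylated 4'-hydroxy-3'-prenylacetophenone and buffered desilylation finish the diketone.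

Key step: step 4

Remarks on the chemistry:
- The target has no stereocentre and is achiral, so no enantiomer has to be secured. It is drawn as the diketo tautomer.
- Triene 8 is made and used as the racemate; its C5 centre and its C1=C2 geometry are erased in step 4.
- All three oxygens of 8 carry TMS, so that one mild acidic work-up frees them together.
- Chromene numbering (O1, C2–C4, C4a, C5–C8, C8a) is used throughout.

Step 1
Reactants: 1 methyl acetoacetate; 2 3-methylbut-2-enal
Product: 4 methyl 5-hydroxy-7-methyl-3-oxooct-6-enoate (racemic), via dilithium dianion of methyl acetoacetate 3 (not isolated)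
Conditions: LDA (2.1 equiv), THF, −78→0 °C; 2, −78 °C; AcOH, −78 °C
Reagents that add atoms: none
Why: Huckin–Weiler dianion aldol addition, in which the more basic γ-carbanion of 3 adds 1,2 to the aldehyde carbonyl of the enal as hard lithium nucleophiles do; the new carbinol centre is formed racemic, which is harmless because step 4 erases it.

Step 2
Reactants: 4 methyl 5-hydroxy-7-methyl-3-oxooct-6-enoate
Product: 6 methyl 7-methyl-3,5-bis(trimethylsilyloxy)octa-2,6-dienoate, via methyl 7-methyl-3-oxo-5-(trimethylsilyloxy)oct-6-enoate 5 (not isolated)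
Conditions: TMSCl (2.5 equiv), Et3N (3 equiv), PhMe, 0→23 °C; filtered under Ar, concentrated
Reagents that add atoms: chlorotrimethylsilane, C[Si](C)(C)Cl
Why: O-silylation of the alcohol and, by amine-mediated soft enolisation, of the β-keto ester (first half of the standard preparation of 1-methoxy-1,3-bis(silyloxy)dienes); the C2=C3 geometry does not matter because this bond becomes single in 8.

Step 3
Reactants: 6 methyl 7-methyl-3,5-bis(trimethylsilyloxy)octa-2,6-dienoate
Product: 8 (1Z,3Z)-1-methoxy-7-methyl-1,3,5-tris(trimethylsilyloxy)octa-1,3,6-triene (racemic), via lithium dienolate of 6 7 (not isolated)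
Conditions: LDA (1.3 equiv), THF, −78 °C; TMSCl (1.5 equiv), −78→0 °C; hexane, filtered under Ar, used crude
Reagents that add atoms: chlorotrimethylsilane, C[Si](C)(C)Cl
Why: Kinetic γ-deprotonation of the 3-silyloxy enoate and O-silylation of the extended dienolate 7 (second half of the same diene preparation), which for 4-substituted dienes of this class gives the 3Z enol ether with the side chain trans to C2; holding 7 at −78 °C and trapping it at once should forestall β-elimination of the C5 silyloxy group.

Step 4
Reactants: 8 (1Z,3Z)-1-methoxy-7-methyl-1,3,5-tris(trimethylsilyloxy)octa-1,3,6-triene; 9 methyl propiolate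
Product: 14 methyl 7-hydroxy-2,2-dimethyl-2H-chromene-6-carboxylate, via methyl 6-methoxy-3-[3-methyl-1-(trimethylsilyloxy)but-2-en-1-yl]-4,6-bis(trimethylsilyloxy)cyclohexa-1,4-diene-1-carboxylate 10 (not isolated), via methyl 5-[3-methyl-1-(trimethylsilyloxy)but-2-en-1-yl]-2,4-bis(trimethylsilyloxy)benzoate 11 (not isolated), via methyl 2,4-dihydroxy-5-(1-hydroxy-3-methylbut-2-en-1-yl)benzoate 12 (not isolated), via methyl (3Z)-6-hydroxy-3-(3-methylbut-2-en-1-ylidene)-4-oxocyclohexa-1,5-diene-1-carboxylate 13 (not isolated)
Conditions: 9 (2 equiv), PhMe, 23→80 °C; then 1 M aq HCl, THF, 23 °C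
Reagents that add atoms: none
Why: Proposed new method: the diene terminus C4 of 8 (the future C4a), pushed by the C1 and C3 oxygens, bonds to the β-carbon of 9 and C1 to the α-carbon, in an asynchronous [4+2] addition or its Michael–Claisen equivalent, to give 10; 1,4-loss of methanol aromatises 10 to 11, aqueous acid strips the three TMS groups to 12, and the carbinol of 12, benzylic, allylic and ortho/para to two phenols, ionises to the ortho-quinone methide 13. The closest known reactions are the Diels–Alder/aromatisation of 1-methoxy-1,3-bis(silyloxy)dienes with propiolates to 2,4-dihydroxybenzoates and the dehydrative closure of ortho-hydroxyaryl allylic carbinols to 2H-chromenes; what is new is their telescoping with a diene that is branched at its reacting terminus. Ring A closes by the [4+2] cycloaddition (bonds C4a–C5 and C6–C7) followed by aromatisation, and the pyran closes by thermal oxa-6π electrocyclisation of 13 (bond O1–C2). No stereocentre is formed, and the carbinol centre and the two sp3 ring centres of 10 are erased. The regioselectivity needed, the ester next to C7–O and para to C8a–O, should follow from the polarity match of the nucleophilic C4 terminus with the propiolate β-carbon; the 3Z geometry keeps the branched side chain outside the s-cis diene, and because O1 is the only phenol ortho to the carbinol, only the linear chromene can form.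

Step 5
Reactants: 14 methyl 7-hydroxy-2,2-dimethyl-2H-chromene-6-carboxylate
Product: 15 methyl 7-(tert-butyldimethylsilyloxy)-2,2-dimethyl-2H-chromene-6-carboxylate
Conditions: TBSCl (1.5 equiv), imidazole (3 equiv), DMF, 23→40 °C
Reagents that add atoms: tert-butyldimethylsilyl chloride, CC(C)(C)[Si](C)(C)Cl
Why: Imidazole-promoted silylation (Corey protocol) of the only hydroxyl of 14, the hydrogen-bonded C7 phenol, so that the ester is not deactivated as a phenoxide salicylate in step 8.

Step 6
Reactants: 16 4'-hydroxyacetophenone; 17 prenyl bromide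
Product: 18 1-[4-hydroxy-3-(3-methylbut-2-en-1-yl)phenyl]ethan-1-one
Conditions: KOH (10% aq), 17 (1.1 equiv), 0→23 °C
Reagents that add atoms: none
Why: Ortho C-alkylation of a para-blocked phenoxide by an allylic bromide in water, where hydrogen bonding to the phenoxide oxygen favours attack through carbon; the O-prenyl ether formed alongside stays in the neutral fraction and is removed by base extraction and chromatography.

Step 7
Reactants: 18 1-[4-hydroxy-3-(3-methylbut-2-en-1-yl)phenyl]ethan-1-one
Product: 19 1-[4-(tert-butyldimethylsilyloxy)-3-(3-methylbut-2-en-1-yl)phenyl]ethan-1-one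
Conditions: TBSCl (1.2 equiv), imidazole (2.5 equiv), DMF, 23 °C
Reagents that add atoms: tert-butyldimethylsilyl chloride, CC(C)(C)[Si](C)(C)Cl
Why: Standard imidazole-promoted silylation of the phenol, which removes the acidic proton before the enolate chemistry of step 8.

Step 8
Reactants: 19 1-[4-(tert-butyldimethylsilyloxy)-3-(3-methylbut-2-en-1-yl)phenyl]ethan-1-one; 15 methyl 7-(tert-butyldimethylsilyloxy)-2,2-dimethyl-2H-chromene-6-carboxylate
Product: 21 1-[7-(tert-butyldimethylsilyloxy)-2,2-dimethyl-2H-chromen-6-yl]-3-[4-(tert-butyldimethylsilyloxy)-3-(3-methylbut-2-en-1-yl)phenyl]propane-1,3-dione, via lithium 1-[4-(tert-butyldimethylsilyloxy)-3-(3-methylbut-2-en-1-yl)phenyl]ethen-1-olate 20 (not isolated)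
Conditions: 19 (1.3 equiv), LiHMDS (2.6 equiv), THF, −78 °C; 15, −78→0 °C; AcOH
Reagents that add atoms: none
Why: Crossed Claisen condensation, in which the preformed lithium enolate 20 attacks the methyl ester of 15 (no α-hydrogen) and the excess amide base deprotonates the 1,3-diketone as it forms, which pulls the condensation to completion.

Step 9
Reactants: 21 1-[7-(tert-butyldimethylsilyloxy)-2,2-dimethyl-2H-chromen-6-yl]-3-[4-(tert-butyldimethylsilyloxy)-3-(3-methylbut-2-en-1-yl)phenyl]propane-1,3-dione
Product: 22 glyinflanin C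
Conditions: TBAF (2.4 equiv), AcOH (2.6 equiv), THF, 0 °C
Reagents that add atoms: none
Why: Fluoride cleavage of both aryl silyl ethers, buffered with acetic acid so that neither retro-Claisen cleavage nor cyclodehydration of the 2'-hydroxy-1,3-diketone to a flavone (which needs strong acid) can set in; the prenyl group and the chromene are inert to these conditions.

Compound list
1 | methyl acetoacetate | COC(=O)CC(C)=O | starting material
2 | 3-methylbut-2-enal | CC(C)=CC=O | starting material
3 | dilithium dianion of methyl acetoacetate | [Li+].[Li+].[CH2-]C(=O)[CH-]C(=O)OC | intermediate (not isolated)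
4 | methyl 5-hydroxy-7-methyl-3-oxooct-6-enoate (racemic) | COC(=O)CC(=O)CC(O)C=C(C)C | intermediate
5 | methyl 7-methyl-3-oxo-5-(trimethylsilyloxy)oct-6-enoate (racemic) | COC(=O)CC(=O)CC(O[Si](C)(C)C)C=C(C)C | intermediate (not isolated)
6 | methyl 7-methyl-3,5-bis(trimethylsilyloxy)octa-2,6-dienoate (racemic, 2E/2Z mixture) | COC(=O)C=C(O[Si](C)(C)C)CC(O[Si](C)(C)C)C=C(C)C | intermediate
7 | lithium dienolate of 6 (lithium (1E,3Z)-1-methoxy-7-methyl-3,5-bis(trimethylsilyloxy)octa-1,3,6-trien-1-olate) | [Li+].CO/C([O-])=C/C(O[Si](C)(C)C)=C/C(O[Si](C)(C)C)C=C(C)C | intermediate (not isolated)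
8 | (1Z,3Z)-1-methoxy-7-methyl-1,3,5-tris(trimethylsilyloxy)octa-1,3,6-triene (racemic at C5) | CO/C(O[Si](C)(C)C)=C/C(O[Si](C)(C)C)=C/C(O[Si](C)(C)C)C=C(C)C | intermediate
9 | methyl propiolate | C#CC(=O)OC | starting material
10 | methyl 6-methoxy-3-[3-methyl-1-(trimethylsilyloxy)but-2-en-1-yl]-4,6-bis(trimethylsilyloxy)cyclohexa-1,4-diene-1-carboxylate (diastereomer mixture) | COC(=O)C1=CC(C(O[Si](C)(C)C)C=C(C)C)C(O[Si](C)(C)C)=CC1(OC)O[Si](C)(C)C | intermediate (not isolated)
11 | methyl 5-[3-methyl-1-(trimethylsilyloxy)but-2-en-1-yl]-2,4-bis(trimethylsilyloxy)benzoate (racemic) | COC(=O)c1cc(C(O[Si](C)(C)C)C=C(C)C)c(O[Si](C)(C)C)cc1O[Si](C)(C)C | intermediate (not isolated)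
12 | methyl 2,4-dihydroxy-5-(1-hydroxy-3-methylbut-2-en-1-yl)benzoate (racemic) | COC(=O)c1cc(C(O)C=C(C)C)c(O)cc1O | intermediate (not isolated)
13 | methyl (3Z)-6-hydroxy-3-(3-methylbut-2-en-1-ylidene)-4-oxocyclohexa-1,5-diene-1-carboxylate (ortho-quinone methide) | COC(=O)C1=C/C(=C/C=C(C)C)C(=O)C=C1O | intermediate (not isolated)
14 | methyl 7-hydroxy-2,2-dimethyl-2H-chromene-6-carboxylate | COC(=O)c1cc2c(cc1O)OC(C)(C)C=C2 | intermediate
15 | methyl 7-(tert-butyldimethylsilyloxy)-2,2-dimethyl-2H-chromene-6-carboxylate | COC(=O)c1cc2c(cc1O[Si](C)(C)C(C)(C)C)OC(C)(C)C=C2 | intermediate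
16 | 4'-hydroxyacetophenone | CC(=O)c1ccc(O)cc1 | starting material
17 | prenyl bromide | CC(C)=CCBr | starting material
18 | 1-[4-hydroxy-3-(3-methylbut-2-en-1-yl)phenyl]ethan-1-one | CC(=O)c1ccc(O)c(CC=C(C)C)c1 | intermediate
19 | 1-[4-(tert-butyldimethylsilyloxy)-3-(3-methylbut-2-en-1-yl)phenyl]ethan-1-one | CC(=O)c1ccc(O[Si](C)(C)C(C)(C)C)c(CC=C(C)C)c1 | intermediate
20 | lithium 1-[4-(tert-butyldimethylsilyloxy)-3-(3-methylbut-2-en-1-yl)phenyl]ethen-1-olate | [Li+].[O-]C(=C)c1ccc(O[Si](C)(C)C(C)(C)C)c(CC=C(C)C)c1 | intermediate (not isolated)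
21 | 1-[7-(tert-butyldimethylsilyloxy)-2,2-dimethyl-2H-chromen-6-yl]-3-[4-(tert-butyldimethylsilyloxy)-3-(3-methylbut-2-en-1-yl)phenyl]propane-1,3-dione | CC(C)=CCc1cc(C(=O)CC(=O)c2cc3c(cc2O[Si](C)(C)C(C)(C)C)OC(C)(C)C=C3)ccc1O[Si](C)(C)C(C)(C)C | intermediate
22 | glyinflanin C, 1-(7-hydroxy-2,2-dimethyl-2H-chromen-6-yl)-3-[4-hydroxy-3-(3-methylbut-2-en-1-yl)phenyl]propane-1,3-dione (achiral) | CC(C)=CCc1cc(C(=O)CC(=O)c2cc3c(cc2O)OC(C)(C)C=C3)ccc1O | target

Total step count: 9. Longest linear sequence: 7 (steps 1, 2, 3, 4, 5, 8, 9).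

Steps most likely to fail

1. Step 4 (Proposed new method). The [4+2] addition may be too slow at the α-branched diene terminus, so that the triene is lost to protodesilylation or to ionisation of its doubly activated C5 silyloxy group before ring A exists. In the acid stage the cation may also be drained by oligomerisation of the quinone methide. The fallback uses known chemistry, sets out from 1 and 9 and comes back at 14; it attaches C4 after the arene exists and controls the position by halogenation. Methyl acetoacetate 1 would be silylated (TMSCl, Et3N) to methyl 3-(trimethylsilyloxy)but-2-enoate F1 and then (LDA, TMSCl, −78 °C) to the unbranched 1-methoxy-1,3-bis(trimethylsilyloxy)buta-1,3-diene F2. Its Diels–Alder addition to 9 with acidic work-up is the precedented case and should give methyl 2,4-dihydroxybenzoate F3 through the same two ring A bonds. Bromination (Br2, AcOH, 23 °C) should go para to the C2 hydroxyl and away from the flanked C3 to give methyl 5-bromo-2,4-dihydroxybenzoate F4. Heck coupling with 2-methylbut-3-en-2-ol (Pd(OAc)2, P(o-tol)3, Et3N, DMF, 100 °C) should give methyl 2,4-dihydroxy-5-[(E)-3-hydroxy-3-methylbut-1-en-1-yl]benzoate F5. Catalytic acid (PPTS, PhMe, 80 °C) would ionise the tertiary allylic alcohol to the same cation and quinone methide 13, which closes to 14.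

2. Step 3. The dienolate 7 carries a silyloxy group β to its carbanionic terminus and may expel it (E1cB) before it is trapped, and the triene may hydrolyse on isolation. The fallback sets out from 1 and 2 and comes back at 14; it carries the C5 oxygen as a methyl ether, a much poorer leaving group that cannot migrate, and builds the chain by acetal chemistry instead of the dianion aldol. 3-Methylbut-2-enal 2 would be converted (HC(OMe)3, MeOH, cat. PPTS) into 1,1-dimethoxy-3-methylbut-2-ene F6. Mukaiyama-type addition of the unbranched diene F2 (made from 1 as in the first fallback) to F6 (cat. TMSOTf, CH2Cl2, −78 °C) should occur through the diene terminus at the acetal carbon and give the stable keto ester methyl 5-methoxy-7-methyl-3-oxooct-6-enoate F7. The two silylations of steps 2 and 3 would then give methyl 5-methoxy-7-methyl-3-(trimethylsilyloxy)octa-2,6-dienoate F8 and (1Z,3Z)-1,5-dimethoxy-7-methyl-1,3-bis(trimethylsilyloxy)octa-1,3,6-triene F9. F9 would enter step 4 with 9 unchanged; the benzylic methyl ether ionises under the same acid with loss of methanol, and the route is rejoined at 14.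

3. Step 8. The O7 silyl group may be transferred to the enolate or cleaved by the methoxide set free, which would leave an unreactive phenoxide ester, and acylation at the ester shielded by the ortho silyloxy group may be slow. The fallback sets out from 15 and comes back at 21; it replaces the acylation by an aldol addition and an oxidation. Ester 15 would be reduced (DIBAL-H, CH2Cl2, −78 °C) to [7-(tert-butyldimethylsilyloxy)-2,2-dimethyl-2H-chromen-6-yl]methanol F10 and oxidised (MnO2, CH2Cl2) to 7-(tert-butyldimethylsilyloxy)-2,2-dimethyl-2H-chromene-6-carbaldehyde F11. Addition of enolate 20 (THF, −78 °C, cold quench) should give the β-hydroxy ketone 3-[7-(tert-butyldimethylsilyloxy)-2,2-dimethyl-2H-chromen-6-yl]-1-[4-(tert-butyldimethylsilyloxy)-3-(3-methylbut-2-en-1-yl)phenyl]-3-hydroxypropan-1-one F12, and Dess–Martin oxidation (NaHCO3, CH2Cl2) would deliver 21.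

Further compounds
F1 | step 4 | methyl 3-(trimethylsilyloxy)but-2-enoate | COC(=O)C=C(C)O[Si](C)(C)C
F2 | step 4 | 1-methoxy-1,3-bis(trimethylsilyloxy)buta-1,3-diene | COC(O[Si](C)(C)C)=CC(=C)O[Si](C)(C)C
F3 | step 4 | methyl 2,4-dihydroxybenzoate | COC(=O)c1ccc(O)cc1O
F4 | step 4 | methyl 5-bromo-2,4-dihydroxybenzoate | COC(=O)c1cc(Br)c(O)cc1O
F5 | step 4 | methyl 2,4-dihydroxy-5-[(E)-3-hydroxy-3-methylbut-1-en-1-yl]benzoate | COC(=O)c1cc(/C=C/C(C)(C)O)c(O)cc1O
F6 | step 3 | 1,1-dimethoxy-3-methylbut-2-ene | COC(OC)C=C(C)C
F7 | step 3 | methyl 5-methoxy-7-methyl-3-oxooct-6-enoate (racemic) | COC(=O)CC(=O)CC(OC)C=C(C)C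
F8 | step 3 | methyl 5-methoxy-7-methyl-3-(trimethylsilyloxy)octa-2,6-dienoate (racemic) | COC(=O)C=C(O[Si](C)(C)C)CC(OC)C=C(C)C
F9 | step 3 | (1Z,3Z)-1,5-dimethoxy-7-methyl-1,3-bis(trimethylsilyloxy)octa-1,3,6-triene (racemic) | CO/C(O[Si](C)(C)C)=C/C(O[Si](C)(C)C)=C/C(OC)C=C(C)C
F10 | step 8 | [7-(tert-butyldimethylsilyloxy)-2,2-dimethyl-2H-chromen-6-yl]methanol | OCc1cc2c(cc1O[Si](C)(C)C(C)(C)C)OC(C)(C)C=C2
F11 | step 8 | 7-(tert-butyldimethylsilyloxy)-2,2-dimethyl-2H-chromene-6-carbaldehyde | O=Cc1cc2c(cc1O[Si](C)(C)C(C)(C)C)OC(C)(C)C=C2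
F12 | step 8 | 3-[7-(tert-butyldimethylsilyloxy)-2,2-dimethyl-2H-chromen-6-yl]-1-[4-(tert-butyldimethylsilyloxy)-3-(3-methylbut-2-en-1-yl)phenyl]-3-hydroxypropan-1-one (racemic) | CC(C)=CCc1cc(C(=O)CC(O)c2cc3c(cc2O[Si](C)(C)C(C)(C)C)OC(C)(C)C=C3)ccc1O[Si](C)(C)C(C)(C)C
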